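**Remark (assumption on the chemistry):** the quinoline units are read from the SMILES as 6,7-dihydroxyquinolin-5-yl groups. The pyrrole–quinoline axes are assumed not to give separable atropisomers, and the air-sensitive bis-catechol target is handled under argon.

## Retrosynthetic overview

1. Last bonds cut: the four aryl O–CH3 bonds and the N1–CH2 bond between the azecane nitrogen and the propyl linker. This gives (S)-3-methylazecane and 1-(3-chloropropyl)-3,4-bis(6,7-dimethoxyquinolin-5-yl)pyrrole.
2. The strategy rests on the ten-membered azecane (ring A): its C4–C10 heptamethylene run has no functional group. A transient C8=C9 alkene, allylic to N1, closes the ring by metathesis of an N-allyl-N-benzyl diene amide (C2 as lactam carbonyl) and is then hydrogenated away.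
3. C3 (S) comes from (R)-3-bromo-2-methylpropan-1-ol. Its CH2Br carbon becomes C4 (copper-catalysed coupling with pent-4-enylmagnesium bromide) and its CH2OH carbon becomes C2.
4. The two pyrrole C3/C4–quinoline C5 bonds come from a twofold Suzuki coupling of a pyrrole-3,4-bis(boronate) with 5-bromo-6,7-dimethoxyquinoline. The pyridine ring of that quinoline is annulated onto 2-bromoisovanillin (nitration, Wittig, reductive cyclisation).
5. Ring order: ring A (step 6) and the quinoline pyridine ring (step 13) are made on separate branches; the pyrrole and benzo rings are bought.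

Key step: step 6

## Route

**Step 1**
Reactants: 1 (R)-3-bromo-2-methylpropan-1-ol
Product: 2 (R)-(3-bromo-2-methylpropoxy)(tert-butyl)dimethylsilane
Conditions: TBSCl, imidazole, CH2Cl2, 0 °C → rt
Reagents that add atoms: tert-butyldimethylsilyl chloride, CC(C)(C)[Si](C)(C)Cl
Why: Imidazole-promoted silylation of the primary alcohol masks the hydroxyl against the Grignard reagent of step 2 and leaves the C–Br bond and the stereocentre untouched.

**Step 2**
Reactants: 2 (R)-(3-bromo-2-methylpropoxy)(tert-butyl)dimethylsilane; 3 5-bromopent-1-ene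
Product: 5 (S)-tert-butyldimethyl[(2-methyloct-7-en-1-yl)oxy]silane, via pent-4-enylmagnesium bromide 4 (not isolated)
Conditions: 3, Mg, THF, rt; then 2, Li2CuCl4 (cat.), NMP, THF, 0 °C → rt
Reagents that add atoms: none
Why: Copper-catalysed sp3–sp3 Grignard cross-coupling (Kochi coupling) displaces the primary bromide; the stereocentre is beta to the reacting carbon and is not involved, the descriptor changing from R to S only through the change in CIP priorities.

**Step 3**
Reactants: 5 (S)-tert-butyldimethyl[(2-methyloct-7-en-1-yl)oxy]silane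
Product: 6 (S)-2-methyloct-7-en-1-ol
Conditions: p-TsOH·H2O (cat.), MeOH, rt
Reagents that add atoms: none
Why: Acid-catalysed methanolysis of the silyl ether frees the primary alcohol without touching the terminal alkene or the stereocentre.

**Step 4**
Reactants: 6 (S)-2-methyloct-7-en-1-ol
Product: 8 (S)-2-methyloct-7-enoic acid, via (S)-2-methyloct-7-enal 7 (not isolated)
Conditions: TEMPO (cat.), PhI(OAc)2, MeCN/H2O, rt
Reagents that add atoms: water, O
Why: Oxoammonium (TEMPO/PhI(OAc)2) oxidation takes the alcohol through the aldehyde hydrate to the acid under near-neutral conditions that should not enolise the alpha-methyl aldehyde and that spare the terminal alkene.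

**Step 5**
Reactants: 8 (S)-2-methyloct-7-enoic acid; 9 N-allylbenzylamine
Product: 10 (S)-N-allyl-N-benzyl-2-methyloct-7-enamide
Conditions: EDC·HCl, HOBt, iPr2NEt, CH2Cl2, 0 °C → rt
Reagents that add atoms: none
Why: Carbodiimide amide coupling through the HOBt active ester acylates the secondary amine; a simple alpha-alkyl acid has no particular tendency to racemise under these conditions.

**Step 6**
Reactants: 10 (S)-N-allyl-N-benzyl-2-methyloct-7-enamide
Product: 11 (S,Z)-1-benzyl-3-methyl-3,4,5,6,7,10-hexahydroazecin-2(1H)-one (alkene geometry immaterial)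
Conditions: second-generation Grubbs catalyst (10 mol %, two portions), toluene (1 mM), 80 °C, argon sparge
Reagents that add atoms: none
Why: Ring-closing alkene metathesis by the Chauvin mechanism: the ruthenium alkylidene loads onto the unhindered oct-7-enyl terminus, undergoes intramolecular [2+2] cycloaddition with the N-allyl alkene, and cycloreversion of the ruthenacyclobutane expels ethylene and forms C8=C9. The closest known reaction type is ring-closing metathesis of tertiary N-allyl diene amides to medium-ring unsaturated lactams. Ring A (ten-membered lactam) is closed by head-to-tail union of the two terminal alkenes, with the new endocyclic alkene allylic to N1. No stereocentre is created; C3 comes from the chiral pool and is not epimerised under the neutral conditions, and the alkene geometry does not matter because step 7 saturates it. The step needs cyclisation over acyclic diene metathesis oligomerisation, which is secured by high dilution with portionwise catalyst addition, by removal of ethylene, by the non-basic amide nitrogen that cannot bind the catalyst, and by the tertiary amide rotamer that holds the allyl group syn to the acyl chain.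

**Step 7**
Reactants: 11 (S,Z)-1-benzyl-3-methyl-3,4,5,6,7,10-hexahydroazecin-2(1H)-one
Product: 12 (S)-1-benzyl-3-methylazecan-2-one
Conditions: H2 (1 atm), Pd/C, EtOAc, rt
Reagents that add atoms: none
Why: Heterogeneous catalytic hydrogenation saturates the disubstituted ring alkene, and an N-benzyl amide is not hydrogenolysed under these mild conditions.

**Step 8**
Reactants: 12 (S)-1-benzyl-3-methylazecan-2-one
Product: 13 (S)-1-benzyl-3-methylazecane
Conditions: LiAlH4, THF, reflux; aq. NaOH work-up
Reagents that add atoms: none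
Why: LiAlH4 reduction of a tertiary lactam proceeds through the iminium ion to the tertiary amine, converting C2 to CH2 without affecting C3.

**Step 9**
Reactants: 13 (S)-1-benzyl-3-methylazecane
Product: 14 (S)-3-methylazecane
Conditions: H2 (3 bar), Pd(OH)2/C, EtOH, rt
Reagents that add atoms: none
Why: Hydrogenolysis of the benzylic C–N bond over Pd(OH)2 on carbon gives the secondary amine and toluene.

**Step 10**
Reactants: 15 2-bromo-3-hydroxy-4-methoxybenzaldehyde (2-bromoisovanillin)
Product: 16 2-bromo-3-hydroxy-4-methoxy-6-nitrobenzaldehyde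
Conditions: HNO3 (65 %, 1.1 equiv), AcOH, 10–15 °C
Reagents that add atoms: nitric acid, O[N+](=O)[O-]
Why: Electrophilic aromatic nitration directed by the free phenol: both positions ortho to OH (C2 and C4) are substituted, so the nitronium ion should enter para to OH at C6, the carbon that becomes C8a of the quinoline.

**Step 11**
Reactants: 16 2-bromo-3-hydroxy-4-methoxy-6-nitrobenzaldehyde
Product: 17 2-bromo-3,4-dimethoxy-6-nitrobenzaldehyde
Conditions: MeI, K2CO3, DMF, 40 °C
Reagents that add atoms: iodomethane, CI
Why: Williamson O-methylation of the acidic nitrophenol (SN2 on MeI) completes the dimethyl catechol mask.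

**Step 12**
Reactants: 17 2-bromo-3,4-dimethoxy-6-nitrobenzaldehyde
Product: 18 (E)-3-(2-bromo-3,4-dimethoxy-6-nitrophenyl)prop-2-enal
Conditions: Ph3P=CHCHO (1.1 equiv), toluene, 80 °C
Reagents that add atoms: (triphenylphosphoranylidene)acetaldehyde, O=CC=P(c1ccccc1)(c1ccccc1)c1ccccc1
Why: Wittig olefination with the stabilised formylmethylene ylide gives the (E)-enal; the electron-poor nitrobenzaldehyde reacts faster than the enal product, so about one equivalent of ylide should hold back double homologation.

**Step 13**
Reactants: 18 (E)-3-(2-bromo-3,4-dimethoxy-6-nitrophenyl)prop-2-enal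
Product: 20 5-bromo-6,7-dimethoxyquinoline, via aminocinnamaldehyde 19 (not isolated)
Conditions: Fe powder, AcOH/EtOH, 80 °C
Reagents that add atoms: none
Why: Béchamp-type nitro reduction gives the o-aminocinnamaldehyde, which in the hot acid isomerises about the C=C bond by reversible conjugate addition and cyclodehydrates by intramolecular imine formation (Friedländer-type closure of the pyridine ring); the aryl bromide is inert to Fe/AcOH.

**Step 14**
Reactants: 21 1-(triisopropylsilyl)-1H-pyrrole
Product: 22 3,4-dibromo-1-(triisopropylsilyl)-1H-pyrrole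
Conditions: NBS (2.0 equiv), THF, −78 °C → rt
Reagents that add atoms: N-bromosuccinimide, O=C1CCC(=O)N1Br
Why: Electrophilic bromination in which the bulky N-silyl group shields C2 and C5, so that both bromine atoms enter the beta positions C3 and C4.

**Step 15**
Reactants: 22 3,4-dibromo-1-(triisopropylsilyl)-1H-pyrrole
Product: 23 3,4-bis(4,4,5,5-tetramethyl-1,3,2-dioxaborolan-2-yl)-1-(triisopropylsilyl)-1H-pyrrole
Conditions: HBpin, Et3N, PdCl2(MeCN)2 (cat.), SPhos, 1,4-dioxane, 90 °C
Reagents that add atoms: pinacolborane, CC1(C)OBOC1(C)C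
Why: Palladium-catalysed borylation of aryl bromides with pinacolborane and Et3N (Masuda borylation) converts both C–Br bonds into C–B bonds, with the N-silyl group keeping the pyrrole stable.

**Step 16**
Reactants: 23 3,4-bis(4,4,5,5-tetramethyl-1,3,2-dioxaborolan-2-yl)-1-(triisopropylsilyl)-1H-pyrrole; 20 5-bromo-6,7-dimethoxyquinoline (2.3 equiv)
Product: 25 5,5'-(1H-pyrrole-3,4-diyl)bis(6,7-dimethoxyquinoline), via N-silyl bis(quinolyl)pyrrole 24 (not isolated)
Conditions: Pd(OAc)2 (cat.), SPhos, K3PO4, toluene/H2O, 100 °C; then TBAF, THF, rt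
Reagents that add atoms: none
Why: Twofold Suzuki–Miyaura coupling in which SPhos supports oxidative addition into the ortho-methoxy, peri-hindered C5–Br bond and transmetalation of the pyrrol-3-yl boronate, after which fluoride cleaves the N–Si bond.

**Step 17**
Reactants: 25 5,5'-(1H-pyrrole-3,4-diyl)bis(6,7-dimethoxyquinoline); 26 1-bromo-3-chloropropane
Product: 27 5,5'-[1-(3-chloropropyl)-1H-pyrrole-3,4-diyl]bis(6,7-dimethoxyquinoline)
Conditions: NaH, DMF, 0 °C; then 26 (3 equiv), 0 °C → rt
Reagents that add atoms: none
Why: SN2 N-alkylation of the sodium pyrrolide, which displaces bromide much faster than chloride; the excess dihalide suppresses bridging of two pyrroles.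

**Step 18**
Reactants: 14 (S)-3-methylazecane; 27 5,5'-[1-(3-chloropropyl)-1H-pyrrole-3,4-diyl]bis(6,7-dimethoxyquinoline)
Product: 28 (S)-5,5'-{1-[3-(3-methylazecan-1-yl)propyl]-1H-pyrrole-3,4-diyl}bis(6,7-dimethoxyquinoline)
Conditions: K2CO3, NaI (cat.), MeCN, 80 °C
Reagents that add atoms: none
Why: SN2 N-alkylation of the secondary amine with iodide catalysis (in situ Finkelstein exchange of the primary chloride) forms the N1–CH2 bond, and the hindered tertiary amine product should not quaternise appreciably.

**Step 19**
Reactants: 28 (S)-5,5'-{1-[3-(3-methylazecan-1-yl)propyl]-1H-pyrrole-3,4-diyl}bis(6,7-dimethoxyquinoline)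
Product: 29 (S)-5,5'-{1-[3-(3-methylazecan-1-yl)propyl]-1H-pyrrole-3,4-diyl}bis(quinoline-6,7-diol)
Conditions: BBr3 (excess), CH2Cl2, −78 °C → rt; MeOH, 0 °C; aq. NaHCO3, argon
Reagents that add atoms: none
Why: BBr3 cleavage of the four aryl methyl ethers (Lewis acid complexation, then SN2 attack of bromide on methyl), with excess reagent to allow for complexation of the three basic nitrogens and degassed work-up to protect the bis-catechol.

## Compound list

1 | (R)-3-bromo-2-methylpropan-1-ol | C[C@H](CO)CBr | starting material
2 | (R)-(3-bromo-2-methylpropoxy)(tert-butyl)dimethylsilane | C[C@H](CO[Si](C)(C)C(C)(C)C)CBr | intermediate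
3 | 5-bromopent-1-ene | C=CCCCBr | starting material
4 | pent-4-enylmagnesium bromide | C=CCCC[Mg]Br | intermediate
5 | (S)-tert-butyldimethyl[(2-methyloct-7-en-1-yl)oxy]silane | C[C@@H](CCCCC=C)CO[Si](C)(C)C(C)(C)C | intermediate
6 | (S)-2-methyloct-7-en-1-ol | C[C@@H](CCCCC=C)CO | intermediate
7 | (S)-2-methyloct-7-enal | C[C@@H](CCCCC=C)C=O | intermediate
8 | (S)-2-methyloct-7-enoic acid | C[C@@H](CCCCC=C)C(=O)O | intermediate
9 | N-allylbenzylamine | C=CCNCc1ccccc1 | starting material
10 | (S)-N-allyl-N-benzyl-2-methyloct-7-enamide | C[C@@H](CCCCC=C)C(=O)N(CC=C)Cc1ccccc1 | intermediate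
11 | (S,Z)-1-benzyl-3-methyl-3,4,5,6,7,10-hexahydroazecin-2(1H)-one | C[C@H]1CCCC/C=C\CN(Cc2ccccc2)C1=O | intermediate
12 | (S)-1-benzyl-3-methylazecan-2-one | C[C@H]1CCCCCCCN(Cc2ccccc2)C1=O | intermediate
13 | (S)-1-benzyl-3-methylazecane | C[C@H]1CCCCCCCN(Cc2ccccc2)C1 | intermediate
14 | (S)-3-methylazecane | C[C@H]1CCCCCCCNC1 | intermediate
15 | 2-bromo-3-hydroxy-4-methoxybenzaldehyde | COc1ccc(C=O)c(Br)c1O | starting material
16 | 2-bromo-3-hydroxy-4-methoxy-6-nitrobenzaldehyde | COc1cc([N+](=O)[O-])c(C=O)c(Br)c1O | intermediate
17 | 2-bromo-3,4-dimethoxy-6-nitrobenzaldehyde | COc1cc([N+](=O)[O-])c(C=O)c(Br)c1OC | intermediate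
18 | (E)-3-(2-bromo-3,4-dimethoxy-6-nitrophenyl)prop-2-enal | COc1cc([N+](=O)[O-])c(/C=C/C=O)c(Br)c1OC | intermediate
19 | (E)-3-(6-amino-2-bromo-3,4-dimethoxyphenyl)prop-2-enal | COc1cc(N)c(/C=C/C=O)c(Br)c1OC | intermediate
20 | 5-bromo-6,7-dimethoxyquinoline | COc1cc2ncccc2c(Br)c1OC | intermediate
21 | 1-(triisopropylsilyl)-1H-pyrrole | CC(C)[Si](C(C)C)(C(C)C)n1cccc1 | starting material
22 | 3,4-dibromo-1-(triisopropylsilyl)-1H-pyrrole | CC(C)[Si](C(C)C)(C(C)C)n1cc(Br)c(Br)c1 | intermediate
23 | 3,4-bis(4,4,5,5-tetramethyl-1,3,2-dioxaborolan-2-yl)-1-(triisopropylsilyl)-1H-pyrrole | CC(C)[Si](C(C)C)(C(C)C)n1cc(B2OC(C)(C)C(C)(C)O2)c(B2OC(C)(C)C(C)(C)O2)c1 | intermediate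
24 | 5,5'-[1-(triisopropylsilyl)-1H-pyrrole-3,4-diyl]bis(6,7-dimethoxyquinoline) | CC(C)[Si](C(C)C)(C(C)C)n1cc(-c2c(OC)c(OC)cc3ncccc23)c(-c2c(OC)c(OC)cc3ncccc23)c1 | intermediate
25 | 5,5'-(1H-pyrrole-3,4-diyl)bis(6,7-dimethoxyquinoline) | COc1cc2ncccc2c(-c2c[nH]cc2-c2c(OC)c(OC)cc3ncccc23)c1OC | intermediate
26 | 1-bromo-3-chloropropane | ClCCCBr | starting material
27 | 5,5'-[1-(3-chloropropyl)-1H-pyrrole-3,4-diyl]bis(6,7-dimethoxyquinoline) | COc1cc2ncccc2c(-c2cn(CCCCl)cc2-c2c(OC)c(OC)cc3ncccc23)c1OC | intermediate
28 | (S)-5,5'-{1-[3-(3-methylazecan-1-yl)propyl]-1H-pyrrole-3,4-diyl}bis(6,7-dimethoxyquinoline) | C[C@H]1CCCCCCCN(CCCn2cc(-c3c(OC)c(OC)cc4ncccc34)c(-c3c(OC)c(OC)cc4ncccc34)c2)C1 | intermediate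
29 | (S)-5,5'-{1-[3-(3-methylazecan-1-yl)propyl]-1H-pyrrole-3,4-diyl}bis(quinoline-6,7-diol) | C[C@H]1CCCCCCCN(CCCn2cc(-c3c(O)c(O)cc4ncccc34)c(-c3c(O)c(O)cc4ncccc34)c2)C1 | target

## Step count and risks

Total step count: 19.
Longest linear sequence: 11 steps (1 → 29 through steps 1–9, 18 and 19).

**Steps most likely to fail**

1. **Step 6 (ring-closing metathesis).** Intermolecular metathesis may outrun the ten-membered closure and give oligomers or the cyclic dimer, and alkene migration before closure may lead to ring-contracted lactams. The fallback closes ring A by N-alkylation instead of metathesis. It sets out from alcohol 6 and comes back at amine 14. Cross-metathesis of 6 with acrylonitrile (Hoveyda–Grubbs second-generation catalyst, CH2Cl2, 40 °C) should give (S)-9-hydroxy-8-methylnon-2-enenitrile F1 as an alkene mixture. Hydrogenation of both the alkene and the nitrile (H2, Raney Ni, NH3/MeOH) should give (S)-9-amino-2-methylnonan-1-ol F2. Selective N-sulfonylation (2-nitrobenzenesulfonyl chloride, Et3N, CH2Cl2, 0 °C) should give (S)-N-(9-hydroxy-8-methylnonyl)-2-nitrobenzenesulfonamide F3. Fukuyama–Mitsunobu cyclisation under dilution (PPh3, diethyl azodicarboxylate, toluene/THF, rt) forms the N1–C2 bond and should give (S)-3-methyl-1-[(2-nitrophenyl)sulfonyl]azecane F4. Thiolate cleavage of the sulfonamide (PhSH, K2CO3, DMF, rt) then delivers 14, which enters step 18.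

2. **Step 16 (twofold Suzuki coupling).** The second coupling next to the first bulky quinolyl group may stall, and the remaining pyrrolyl C–B bond may be lost by protodeboronation. The fallback reverses the roles of the partners, so that the pyrrole carries the halides and cannot lose its reactive site by protonolysis. It sets out from bromoquinoline 20 and dibromopyrrole 22 and comes back at 25. Miyaura borylation of 20 (bis(pinacolato)diboron, Pd(dppf)Cl2, KOAc, 1,4-dioxane, 90 °C) should give 6,7-dimethoxy-5-(4,4,5,5-tetramethyl-1,3,2-dioxaborolan-2-yl)quinoline F5. An excess of F5 is then coupled with 22 under anhydrous conditions (Pd2(dba)3, SPhos, K3PO4, toluene, 100 °C) to give 24, and TBAF as in step 16 gives 25.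

3. **Step 10 (nitration of the free phenol).** Nitric acid may oxidise the electron-rich phenol, or ipso attack at C2 may displace bromine, instead of clean para nitration. The fallback inverts the order of the two electrophilic substitutions. It does not start from 15 but replaces it by commercial 5-hydroxy-4-methoxy-2-nitrobenzaldehyde F6, and it comes back at 16. Bromination of F6 (Br2, AcOH, rt to 50 °C) should occur at the only free position ortho to the hydroxyl, between OH and CHO, as it does for isovanillin itself, and give 16, which enters step 11.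

## Further compounds

F1 | step 6 | (S)-9-hydroxy-8-methylnon-2-enenitrile | C[C@@H](CCCCC=CC#N)CO
F2 | step 6 | (S)-9-amino-2-methylnonan-1-ol | C[C@@H](CCCCCCCN)CO
F3 | step 6 | (S)-N-(9-hydroxy-8-methylnonyl)-2-nitrobenzenesulfonamide | C[C@@H](CCCCCCCNS(=O)(=O)c1ccccc1[N+](=O)[O-])CO
F4 | step 6 | (S)-3-methyl-1-[(2-nitrophenyl)sulfonyl]azecane | C[C@H]1CCCCCCCN(S(=O)(=O)c2ccccc2[N+](=O)[O-])C1
F5 | step 16 | 6,7-dimethoxy-5-(4,4,5,5-tetramethyl-1,3,2-dioxaborolan-2-yl)quinoline | COc1cc2ncccc2c(B2OC(C)(C)C(C)(C)O2)c1OC
F6 | step 10 | 5-hydroxy-4-methoxy-2-nitrobenzaldehyde | COc1cc([N+](=O)[O-])c(C=O)cc1O
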